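**Retrosynthetic overview** (carotenoid numbering: ε end C1–C20, ψ end primed)

1. Target 10 ⇒ C13 ε-enyne 8 + CH3 (from Me3Al) + C26 hexaenyl iodide 5. A one-pot syn-methylalumination of the terminal alkyne C9≡C10 followed by Pd/Zn-catalysed alkenyl–alkenyl coupling makes C9–C19 and C10–C11, fixes 9E and completes the octaene.
2. Enabling feature: the E-trisubstituted alkene C9(CH3)=C10H, held between C7=C8 (on C6 of the 2,6,6-trimethylcyclohex-2-ene ε-ring) and the sp2 carbon C11, is the retron of a 2-methylalk-1-enyl metal made from a terminal alkyne. The target is a pure hydrocarbon, so nothing interferes.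
3. 5 ⇒ C25 pentaenal 4 (Takai iodo-olefination adds C11) ⇒ farnesyl phosphonate 2 + C10-dialdehyde 3 (Horner–Wadsworth–Emmons, C11'=C12').
4. 8 ⇒ (R)-α-ionone 6 (methyl ketone → terminal alkyne via the enol phosphate).
5. Rings: none is formed. The single ε-cyclohexene ring and its C6 stereocentre are carried unchanged from 6.

Key step: step 5

Assumption: (R)-(+)-α-ionone is taken as a purchasable enantiopure material (otherwise it is reached from the racemate by the established lipase resolution of α-ionol and re-oxidation); it supplies C6, which no later step deprotonates or ionises.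

All polyenes are handled under argon with exclusion of light.

**Step 1**
Reactants: 1 (2E,6E)-farnesyl bromide
Product: 2 diethyl [(2E,6E)-3,7,11-trimethyldodeca-2,6,10-trien-1-yl]phosphonate
Conditions: P(OEt)3 (3 equiv), neat, 130 °C, EtBr distilled off
Reagents that add atoms: triethyl phosphite, CCOP(OCC)OCC
Why: Michaelis–Arbuzov reaction, in which phosphorus displaces the primary allylic bromide directly (α-attack) and bromide dealkylates the phosphonium, so the 2E,6E geometry should be kept and no stereocentre is involved.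

**Step 2**
Reactants: 2 diethyl (2E,6E)-farnesylphosphonate; 3 (2E,4E,6E)-2,7-dimethylocta-2,4,6-trienedial (C10-dialdehyde, 2.5 equiv)
Product: 4 (2E,4E,6E,8E,10E,14E)-2,7,11,15,19-pentamethylicosa-2,4,6,8,10,14,18-heptaenal (C25 aldehyde)
Conditions: KOtBu (1.05 equiv, slow addition), THF, −30 → 0 °C, dark; excess 3 recovered
Reagents that add atoms: none
Why: Horner–Wadsworth–Emmons olefination of the allylic phosphonate carbanion (α-attack) with an α-methyl enal should give the E-alkene C11'=C12' through reversible addition and syn-elimination, while excess 3 and the lower electrophilicity of the more conjugated product aldehyde should hold the reaction at mono-olefination, as in apo-carotenal chemistry.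

**Step 3**
Reactants: 4 C25 aldehyde
Product: 5 (1E,3E,5E,7E,9E,11E,15E)-1-iodo-3,8,12,16,20-pentamethylhenicosa-1,3,5,7,9,11,15,19-octaene (C26 iodide)
Conditions: CrCl2 (8 equiv), CHI3 (3 equiv), THF–1,4-dioxane, 0 °C → rt, dark; used at once
Reagents that add atoms: iodoform, IC(I)I
Why: Takai iodo-olefination, in which the gem-dichromium species from CHI3/CrCl2 adds to the aldehyde and eliminates Cr–O to give the E-alkenyl iodide (C11), conjugated α-branched enals being good substrates and the alkenes being inert to Cr(II).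

**Step 4**
Reactants: 6 (R)-α-ionone, (3E)-4-[(1R)-2,6,6-trimethylcyclohex-2-en-1-yl]but-3-en-2-one
Product: 8 (6R)-6-[(1E)-but-1-en-3-yn-1-yl]-1,5,5-trimethylcyclohex-1-ene (C13 ε-enyne), via enol phosphate 7 (not isolated)
Conditions: LDA (1.05 equiv), THF, −78 °C; ClP(O)(OEt)2, −78 °C → rt; LDA (2.3 equiv), THF, −78 → 0 °C; aq NH4Cl
Reagents that add atoms: none
Why: Methyl ketone to terminal alkyne by the enol phosphate elimination route: kinetic α'-deprotonation at the CH3 group (not at the γ C6–H), O-phosphorylation, then base-induced β-elimination of diethyl phosphate with the alkyne held as its acetylide, so C6 should stay R.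

**Step 5**
Reactants: 8 C13 ε-enyne (1.3 equiv); 5 C26 iodide (1.0 equiv)
Product: 10 (6R)-7',8'-dihydro-ε,ψ-carotene (all-E; α-zeacarotene), via dienylalane 9 (not isolated)
Conditions: Me3Al (2 equiv), Cp2ZrCl2 (25 mol %), (CH2Cl)2, rt; volatiles and excess Me3Al removed in vacuo; then 5, Pd2(dba)3 (2.5 mol %), P(2-furyl)3 (10 mol %), ZnCl2 (30 mol %), THF–DMF, rt, dark
Reagents that add atoms: trimethylaluminium, C[Al](C)C
Why: Cp2ZrCl2-catalysed syn-methylalumination of the terminal alkyne C9≡C10 puts CH3 on the internal carbon C9 and aluminium on the terminal carbon C10, so C9–C19 and the 9E geometry arise together in alane 9; oxidative addition of Pd(0) into the C11–I bond of 5, Al→Zn→Pd transmetalation of the dienyl group and reductive elimination then form the C10–C11 σ-bond with retention at both alkenyl carbons (Negishi coupling). The closest known reaction type is the one-pot Zr-catalysed carboalumination/Pd–Zn-catalysed alkenyl–alkenyl coupling of conjugated enynes with alkenyl halides, applied to retinoid and carotenoid polyenes. No ring is closed and no stereocentre is created; C6 is neither deprotonated nor ionised under these aprotic, non-basic conditions and should stay R. The step needs regioselectivity (Al at C10), syn-stereoselectivity and chemoselectivity for the alkyne over the ten alkenes of the two partners; the terminal, vinyl-conjugated alkyne secures the first two, and the tri- and 1,2-disubstituted alkenes are inert to the Me–Zr/Al reagent. It also needs alkenyl rather than methyl transfer from aluminium and retention of the 11E geometry of 5; removal of excess Me3Al before the coupling, the faster transfer of sp2 groups through zinc and the mild furylphosphine–Pd catalyst at room temperature in the dark should secure both.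

**Compound list**

1 | (2E,6E)-farnesyl bromide, (2E,6E)-1-bromo-3,7,11-trimethyldodeca-2,6,10-triene | CC(C)=CCC/C(C)=C/CC/C(C)=C/CBr | starting material
2 | diethyl [(2E,6E)-3,7,11-trimethyldodeca-2,6,10-trien-1-yl]phosphonate | CC(C)=CCC/C(C)=C/CC/C(C)=C/CP(=O)(OCC)OCC | intermediate
3 | (2E,4E,6E)-2,7-dimethylocta-2,4,6-trienedial (C10-dialdehyde) | O=C/C(C)=C/C=C/C=C(C)/C=O | starting material
4 | (2E,4E,6E,8E,10E,14E)-2,7,11,15,19-pentamethylicosa-2,4,6,8,10,14,18-heptaenal (C25 aldehyde) | CC(C)=CCC/C(C)=C/CC/C(C)=C/C=C/C(C)=C/C=C/C=C(C)/C=O | intermediate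
5 | (1E,3E,5E,7E,9E,11E,15E)-1-iodo-3,8,12,16,20-pentamethylhenicosa-1,3,5,7,9,11,15,19-octaene (C26 iodide) | CC(C)=CCC/C(C)=C/CC/C(C)=C/C=C/C(C)=C/C=C/C=C(C)/C=C/I | intermediate
6 | (R)-α-ionone, (3E)-4-[(1R)-2,6,6-trimethylcyclohex-2-en-1-yl]but-3-en-2-one | CC(=O)/C=C/[C@H]1C(C)=CCCC1(C)C | starting material
7 | diethyl (3E)-4-[(1R)-2,6,6-trimethylcyclohex-2-en-1-yl]buta-1,3-dien-2-yl phosphate (enol phosphate) | C=C(OP(=O)(OCC)OCC)/C=C/[C@H]1C(C)=CCCC1(C)C | intermediate
8 | (6R)-6-[(1E)-but-1-en-3-yn-1-yl]-1,5,5-trimethylcyclohex-1-ene (C13 ε-enyne) | C#C/C=C/[C@H]1C(C)=CCCC1(C)C | intermediate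
9 | dimethyl{(1E,3E)-2-methyl-4-[(1R)-2,6,6-trimethylcyclohex-2-en-1-yl]buta-1,3-dien-1-yl}alumane (dienylalane) | C[Al](C)/C=C(C)/C=C/[C@H]1C(C)=CCCC1(C)C | intermediate
10 | (6R)-7',8'-dihydro-ε,ψ-carotene, all-E (α-zeacarotene) | CC(C)=CCC/C(C)=C/CC/C(C)=C/C=C/C(C)=C/C=C/C=C(C)/C=C/C=C(C)/C=C/[C@H]1C(C)=CCCC1(C)C | target

**Totals**

Total step count: 5. Longest linear sequence: 4 steps (steps 1, 2, 3, 5); step 4 runs in parallel.

**Steps most likely to fail**

Step 5. The light- and Lewis-acid-sensitive hexaenyl iodide may isomerise or lose iodine before it couples, and methyl transfer from aluminium or homocoupling may compete with the cross-coupling. The fallback sets out from 8 and 4 and comes back at 10. Enyne 8 is carboaluminated as in step 5 and alane 9 is quenched with I2 (THF, −30 °C) to give the isolable dienyl iodide (6R)-6-[(1E,3E)-4-iodo-3-methylbuta-1,3-dien-1-yl]-1,5,5-trimethylcyclohex-1-ene F1. Aldehyde 4 is converted by Cr(II)-mediated boryl-olefination (Cl2CHBpin, CrCl2, LiI, THF, rt) into the more robust (E)-hexaenyl pinacol boronate 2-[(1E,3E,5E,7E,9E,11E,15E)-3,8,12,16,20-pentamethylhenicosa-1,3,5,7,9,11,15,19-octaen-1-yl]-4,4,5,5-tetramethyl-1,3,2-dioxaborolane F2. Suzuki–Miyaura coupling of F1 with F2 (Pd(OAc)2/SPhos, K3PO4, THF–H2O, rt, dark) should then form the same C10–C11 bond and give 10.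

Step 3. The iodo-olefination may proceed with poor E/Z control on the weakly electrophilic, fully conjugated aldehyde, Cr(II) may reductively dimerise the enal, and the product may decompose photochemically during isolation. The fallback sets out from 4 and comes back at 5. Ohira–Bestmann homologation of 4 (dimethyl (1-diazo-2-oxopropyl)phosphonate, K2CO3, MeOH–THF, 0 °C → rt) should give the terminal polyenyne (3E,5E,7E,9E,11E,15E)-3,8,12,16,20-pentamethylhenicosa-3,5,7,9,11,15,19-heptaen-1-yne F3. Hydrozirconation with Cp2Zr(H)Cl (THF, rt, dark) should give by syn-addition the (E)-alkenylzirconocene chloride F4, which is iodinated in the same flask (I2, THF, 0 °C) to give 5 with the 11E geometry fixed by the mechanism.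

Step 4. Enantiopurity may erode through reversible deprotonation of the doubly allylic C6–H by excess LDA on warming, and γ- instead of α'-enolisation may cause double-bond migration. The fallback sets out from 6 and comes back at 8. Haloform cleavage of 6 (NaOCl, NaOH, dioxane–H2O, 0 °C) should give (2E)-3-[(1R)-2,6,6-trimethylcyclohex-2-en-1-yl]prop-2-enoic acid F5. Reduction (LiAlH4, Et2O, 0 °C) should give the allylic alcohol (2E)-3-[(1R)-2,6,6-trimethylcyclohex-2-en-1-yl]prop-2-en-1-ol F6, and MnO2 (CH2Cl2, rt) the enal (2E)-3-[(1R)-2,6,6-trimethylcyclohex-2-en-1-yl]prop-2-enal F7. Colvin homologation of F7 (TMSCHN2, n-BuLi, THF, −78 → 0 °C) should then give 8; in this sequence no amide base meets the substrate above −78 °C.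

**Further compounds**

F1 | step 5 | (6R)-6-[(1E,3E)-4-iodo-3-methylbuta-1,3-dien-1-yl]-1,5,5-trimethylcyclohex-1-ene | I/C=C(C)/C=C/[C@H]1C(C)=CCCC1(C)C
F2 | step 5 | 2-[(1E,3E,5E,7E,9E,11E,15E)-3,8,12,16,20-pentamethylhenicosa-1,3,5,7,9,11,15,19-octaen-1-yl]-4,4,5,5-tetramethyl-1,3,2-dioxaborolane | CC(C)=CCC/C(C)=C/CC/C(C)=C/C=C/C(C)=C/C=C/C=C(C)/C=C/B1OC(C)(C)C(C)(C)O1
F3 | step 3 | (3E,5E,7E,9E,11E,15E)-3,8,12,16,20-pentamethylhenicosa-3,5,7,9,11,15,19-heptaen-1-yne | CC(C)=CCC/C(C)=C/CC/C(C)=C/C=C/C(C)=C/C=C/C=C(C)/C#C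
F4 | step 3 | chloridobis(η5-cyclopentadienyl)[(1E,3E,5E,7E,9E,11E,15E)-3,8,12,16,20-pentamethylhenicosa-1,3,5,7,9,11,15,19-octaen-1-yl]zirconium (drawn with σ-bonded cyclopentadienyl rings) | CC(C)=CCC/C(C)=C/CC/C(C)=C/C=C/C(C)=C/C=C/C=C(C)/C=C/[Zr](Cl)(C1C=CC=C1)C1C=CC=C1
F5 | step 4 | (2E)-3-[(1R)-2,6,6-trimethylcyclohex-2-en-1-yl]prop-2-enoic acid | OC(=O)/C=C/[C@H]1C(C)=CCCC1(C)C
F6 | step 4 | (2E)-3-[(1R)-2,6,6-trimethylcyclohex-2-en-1-yl]prop-2-en-1-ol | OC/C=C/[C@H]1C(C)=CCCC1(C)C
F7 | step 4 | (2E)-3-[(1R)-2,6,6-trimethylcyclohex-2-en-1-yl]prop-2-enal | O=C/C=C/[C@H]1C(C)=CCCC1(C)C
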